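The target is a single 27-membered lactone ring whose carbons C2–C25 (C1 = lactone carbonyl, C26 = OCH2) form an unfunctionalised polymethylene chain. The route rests on disconnecting C11–C12 and exploits that featureless stretch: the bond is made at the alkyne oxidation level, as the central sp–sp bond of a C10≡C11–C12≡C13 diyne, by Eglinton oxidative coupling of two terminal alkyne carbons of like (nucleophilic) polarity, which closes the macrocycle in one operation. The precursor is the open-chain ester of undec-10-ynoic acid with pentadec-14-yn-1-ol, the alcohol arising from propargyl alcohol by alkylation and an alkyne zipper. Exhaustive hydrogenation then erases the diyne.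

Key step: step 4

Remark: the target has no stereocentre and no stereogenic double bond, so no SMILES carries a stereodescriptor; the locants C1 (lactone carbonyl) to C26 (OCH2) are used for the ring carbons throughout.

Step 1
Reactants: 1 prop-2-yn-1-ol (propargyl alcohol); 2 1-bromododecane
Product: 5 pentadec-2-yn-1-ol, via dilithiated prop-2-yn-1-ol 3 (not isolated), via lithium pentadec-2-yn-1-olate 4 (not isolated)
Conditions: n-BuLi (2.1 equiv), THF/DMPU, −78 → 0 °C; then 2, 0 °C → rt; then H2O
Reagents that add atoms: none
Why: Alkylation of a propargylic alcohol dianion: the acetylide carbon of 3 is far more nucleophilic than its lithium alkoxide, so the primary bromide should undergo SN2 C-alkylation and give the C15 chain without a protecting group.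

Step 2
Reactants: 5 pentadec-2-yn-1-ol
Product: 7 pentadec-14-yn-1-ol, via dipotassium salt of pentadec-14-yn-1-ol 6 (not isolated)
Conditions: KH (5 equiv), H2N(CH2)3NH2, rt; then 5, 0 °C → rt; then H2O, 0 °C
Reagents that add atoms: none
Why: Acetylene zipper (potassium 3-aminopropylamide isomerisation): reversible propargyl–allenyl proton shifts move the triple bond along the unbranched chain away from the alkoxide until irreversible deprotonation of the terminal alkyne traps it as acetylide 6, which water protonates to 7.

Step 3
Reactants: 7 pentadec-14-yn-1-ol; 8 undec-10-ynoic acid
Product: 9 pentadec-14-yn-1-yl undec-10-ynoate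
Conditions: DCC (1.1 equiv), DMAP (0.1 equiv), CH2Cl2, 0 °C → rt
Reagents that add atoms: none
Why: Steglich esterification: carbodiimide activation of the acid and DMAP-catalysed acyl transfer to the unhindered primary alcohol proceed under neutral conditions that leave both terminal alkynes untouched.

Step 4
Reactants: 9 pentadec-14-yn-1-yl undec-10-ynoate
Product: 10 1-oxacycloheptacosa-11,13-diyn-2-one
Conditions: Cu(OAc)2·H2O (10 equiv), pyridine/Et2O, 45 °C, syringe-pump addition of 9 over 24 h (final ca. 1 mM)
Reagents that add atoms: none
Why: Pyridine-assisted deprotonation at divalent copper converts both terminal alkynes of 9 into copper acetylides, and two acetylide ligands held on a dinuclear copper core couple with reduction of two Cu(OAc)2 to CuOAc, forging the C11–C12 sp–sp bond. The closest known reaction type is the Eglinton (Glaser-type) oxidative homocoupling of terminal alkynes under high dilution, a classical way to close macrocyclic 1,3-diynes, here uniting two carbons that are both nucleophilic acetylide termini. It closes the single 27-membered ring end-to-end, with the new bond and both triple bonds endocyclic; the ring is large enough to carry the linear C9–C14 rod without strain. No stereocentre is formed. The selectivity needed is ring closure over intermolecular coupling (cyclic dimer, oligomers), which slow addition of 9 into a large excess of oxidant should secure by keeping the stationary concentration of free alkyne very low; because both ends are the same functional group, any intramolecular coupling gives the one product. The ester and the saturated chain are inert to Cu(OAc)2 in pyridine.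

Step 5
Reactants: 10 1-oxacycloheptacosa-11,13-diyn-2-one
Product: 11 26-hexacosanolide (1-oxacycloheptacosan-2-one)
Conditions: H2 (1 atm), 10% Pd/C, EtOAc, rt
Reagents that add atoms: none
Why: Heterogeneous catalytic hydrogenation: the conjugated diyne should take up four equivalents of hydrogen to become the C10–C13 tetramethylene unit, while the alkyl lactone, which has no allylic, propargylic or benzylic C–O bond, is inert.

Compound list
1 | prop-2-yn-1-ol (propargyl alcohol) | C#CCO | starting material
2 | 1-bromododecane | CCCCCCCCCCCCBr | starting material
3 | dilithiated prop-2-yn-1-ol (lithium 3-lithioprop-2-yn-1-olate, not isolated) | [Li+].[Li+].[C-]#CC[O-] | intermediate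
4 | lithium pentadec-2-yn-1-olate (not isolated) | CCCCCCCCCCCCC#CC[O-].[Li+] | intermediate
5 | pentadec-2-yn-1-ol | CCCCCCCCCCCCC#CCO | intermediate
6 | dipotassium salt of pentadec-14-yn-1-ol (acetylide alkoxide, not isolated) | [K+].[K+].[C-]#CCCCCCCCCCCCCC[O-] | intermediate
7 | pentadec-14-yn-1-ol | C#CCCCCCCCCCCCCCO | intermediate
8 | undec-10-ynoic acid | C#CCCCCCCCCC(=O)O | starting material
9 | pentadec-14-yn-1-yl undec-10-ynoate | C#CCCCCCCCCC(=O)OCCCCCCCCCCCCCC#C | intermediate
10 | 1-oxacycloheptacosa-11,13-diyn-2-one | O=C1CCCCCCCCC#CC#CCCCCCCCCCCCCCO1 | intermediate
11 | 26-hexacosanolide (1-oxacycloheptacosan-2-one) | O=C1CCCCCCCCCCCCCCCCCCCCCCCCCO1 | target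

Total step count: 5. Longest linear sequence: 5 steps (1 → 5 → 7 → 9 → 10 → 11; acid 8 enters in step 3).

Steps most likely to fail

Step 4: intermolecular coupling may outrun ring closure, so that cyclic dimer and linear oligomers form in place of the monomeric macrocycle. The fallback sets out from 9 and comes back to the route at 11. Both terminal alkynes of 9 would be hydrated in the anti-Markovnikov sense (disiamylborane, THF, 0 °C; then H2O2, pH 7 phosphate buffer), conditions the ester tolerates, to give 15-oxopentadecyl 11-oxoundecanoate F1. An intramolecular McMurry coupling (TiCl3(DME)1.5, Zn–Cu couple, DME, reflux, syringe-pump addition) would then join C11 and C12 as an alkene. The low-valent titanium surface binds both aldehyde ends, which makes large-ring closure largely independent of ring size, and aldehydes couple far faster than the ester. The product would be 1-oxacycloheptacos-12-en-2-one F2 as an E/Z mixture; hydrogenation of F2 (H2, 10% Pd/C, EtOAc) converges on 11 whatever the alkene geometry.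

Step 2: the triple bond may stall partway along the twelve positions, leaving mixtures of internal alkynols, or the strongly basic medium may degrade the material. The fallback sets out from 8 and comes back at 7. A crossed Kolbe electrolysis of 8 with an excess of monomethyl adipate (MeOH, partial neutralisation with NaOMe, Pt electrodes, constant current) should couple the two decarboxylated radicals to methyl pentadec-14-ynoate F3, which is separated from the two symmetrical dimers. Reduction of F3 (LiAlH4, THF, 0 °C) would give 7 without any isomerisation.

Step 1: the poorly soluble dianion may react sluggishly with the long-chain bromide, with competing O-alkylation and elimination of the bromide. The fallback sets out from 2 and comes back at 5. Bromide 2 would be alkylated with LiC≡CH·H2NCH2CH2NH2 (DMSO, rt) to tetradec-1-yne F4. Its lithium acetylide (n-BuLi, THF, −78 °C) would then add to paraformaldehyde to give 5, so that the carbinol carbon enters as formaldehyde and no dianion is needed.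

Further compounds
F1 | step 4 | 15-oxopentadecyl 11-oxoundecanoate | O=CCCCCCCCCCC(=O)OCCCCCCCCCCCCCCC=O
F2 | step 4 | 1-oxacycloheptacos-12-en-2-one (E/Z mixture) | O=C1CCCCCCCCCC=CCCCCCCCCCCCCCCO1
F3 | step 2 | methyl pentadec-14-ynoate | C#CCCCCCCCCCCCCC(=O)OC
F4 | step 1 | tetradec-1-yne | CCCCCCCCCCCCC#C
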